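A leftover of substrate can be read from the charges of cedar, where the reagent is the limiting reagent: one reagent goes into each target, so the reagent ceiling C, reagent charged over substrate charged, here 50.0%, bounds the target in percent of substrate and leaves the rest of the substrate over.

| flask | substrate | reagent in the second phase | remark | time | volume of the second phase over the first |
|---|---|---|---|---|---|
| delta | 0.020 M | 0.027 M | run made earlier |  |  |
| epsilon | 0.020 M | 0.11 M | run made earlier |  |  |
| elm | 0.020 M | 0.0800 M |  | 2.5 d | 1.0 |
| maple | 0.040 M | 0.0800 M |  | 2.5 d | 1.0 |
| alder | 0.020 M | 0.0200 M |  | 2.5 d | 1.0 |
| cedar | 0.040 M | 0.0200 M |  | 2.5 d | 1.0 |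

| delta: time / d | delta: target / % | epsilon: time / d | epsilon: target / % |
|---|---|---|---|
| 0.333 | 23 | 0.208 | 41 |
| 0.625 | 40 | 0.333 | 53 |
| 1.04 | 52 | 0.500 | 60 |
| 1.25 | 56 | 0.625 | 62 |
| 1.67 | 62 | 1.04 | 65 |
| 2.00 | 65 | 1.67 | 55 |
| 2.50 | 72 | 2.50 | 54 |

(each reading ± 1.5 percentage points)

- in the second phase: reagent in the second phase; everything else is in the first
- charges count per volume of the first phase; a concentration in a rate is the amount of a species over the volume of its own phase; every rate counts per litre of the first phase
- the numbers in the tables scatter by 1.5 percentage points (one standard deviation)
- the earlier runs hold the two phases in the same ratio of volumes as the flask asked about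
- a reading or a percentage of target counts all its forms, free or not

- ranking by amount of target, in percent of the substrate charged, from high to low, at 2.5 d (elm / maple / alder / cedar)
- the amount of target, in percent of the substrate charged of the flask you put first, at 2.5 d
- the amount of target, in percent of the substrate charged of the flask you put last, at 2.5 d

C is the late end of this text's own reckoning for cedar. The early end comes from delta, whose first reading of 23% at 0.333 d used a share 17.0% of its reagent, which gives a first-order uptake constant k = 0.561 d⁻¹. Joined as C(1 − exp(−kt)), the two ends give 37.7% at 2.5 d. Cedar holds twice the substrate of delta, so that figure is taken as the low side, and the reckoning commits cedar to between it and C.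

The forecast, judging from the runs that “A simple irreversible over-reaction doesn't fit”, ranks maple > elm > alder > cedar, with 78% on top (71% to 84%) and 43% last (38% to 48%).

The flask gives maple > elm > alder > cedar, with 75.8% for maple and 42.5% for cedar.

    reagent in the reaction phase ⇌ reagent in the second phase, rate k1*([reagent in the reaction phase] - [reagent in the second phase]/K1) per volume of the first phase (partition coefficient = 1.67, kL = 0.00605 min⁻¹)
    substrate + reagent in the reaction phase → target (k = 0.0895 M⁻¹ min⁻¹)
    reagent in the reaction phase + target → over-reacted product (k = 0.0570 M⁻¹ min⁻¹)
    crystals ⇌ target, rate k4*(cs4 - [target]) while solid is left; crystals form when [target] > cs4 (solubility = 0.650 mM, k = 0.00370 min⁻¹)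

In cedar at 2.50 d, crystals make up 40.2% inside that target, and target plus twice the over-reacted product stands at 46.9% of substrate, with 3.11% still present as reagent in the two phases. Ten times the time, 25.0 d, adds 3 percentage points to cedar: target reaches 45.5%, reagent in the second phase 0%, substrate left 52.3%, and the balance 50.0%. Cedar is close to rest; maple is not, its target falling to 51.9%.

With 0.010 M of substrate, the neighbour of cedar has C = 200%, beyond the substrate itself, so the ceiling forces no leftover. That flask shows target 68.3% and over-reacted product 11.3%, with 20% of substrate still there and 34.4% of reagent in the second phase at 2.50 d.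

The data come from a simulation on assumed constants; the scatter is artificial.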